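**Retrosynthetic overview**
1. 34 ⇒ open the oxepane at O–C16 (Williamson closure comes last) and simplify C11-OAc/C15; the cyclohexane (C1, C10–C14) ⇒ Diels–Alder of methyl vinyl ketone with a 2-silyloxydiene built on C10 of a bicyclic ketone.
2. The C6-OMe/C7-H pair ⇒ syn hydrosilylation/oxidation of a Z C6=C7 bond, delivered from the C3 oxygen.
3. Bicyclic ketone (tetrahydrofuran-3-one bridged by an oxonene) ⇒ ring expansion of a tetrahydropyran: a carbenoid at C9 is captured by the ring oxygen (O–C9 bond; closes the ring O/C2/C1/C10/C9), then a 2,3-shift forms C8–C9, breaks O–C6 and gives the nine-membered ring.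
4. Enabling feature: the oxygen of the C2–O–C9 bridge is the tetrahydropyran oxygen; C2 carries the arm C1–C10(=O)–C9 (diazo carbon 1,5 to O) and C6 is allylic through the isopropenyl unit C7(=C8); the C10 carbonyl stabilises the carbenoid and later anchors the cyclohexane.
5. Tetrahydropyran ⇒ oxa-Michael closure of a chain cut from (S)-linalool (C3 carbinol centre from the pool). Ring order: tetrahydropyran → tetrahydrofuranone + oxonene (key step) → cyclohexane → oxepane.

Key step: step 8

Remark 1: (S)-(+)-linalool and the L-fructose-derived (ent-)Shi ketone are assumed to be purchasable; diazomethane is used as a separately prepared ether solution.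
Remark 2: locants C1–C16 in names and comments follow the skeleton of 34: C2–O–C9 tetrahydrofuran bridge, C1/C10 ring fusion, C3 methyl-bearing ether carbon, C6 methoxy carbon, C7 and C12 methyl-bearing carbons, C11 acetoxy carbon, C14 ring carbon bearing C15(CH3)–C16H2.

**Step 1**
Reactants: 1 (S)-(+)-linalool
Product: 2 (3S)-3,7-dimethyl-3-(triethylsilyloxy)octa-1,6-diene
Conditions: TESOTf, 2,6-lutidine, CH2Cl2, −78 → 0 °C
Reagents that add atoms: triethylsilyl triflate CC[Si](CC)(CC)OS(=O)(=O)C(F)(F)F
Why: Silylation of the hindered tertiary allylic alcohol with a silyl triflate and a hindered base is routine; the C3 stereocentre comes from the chiral pool and the ether later prevents epoxide opening (step 2–4) and O–H insertion (step 8).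

**Step 2**
Reactants: 2
Product: 3 (3S,6S)-6,7-epoxy-3,7-dimethyl-3-(triethylsilyloxy)oct-1-ene
Conditions: L-fructose-derived Shi ketone (30 mol %), Oxone, K2CO3, Bu4NHSO4, MeCN/(MeO)2CH2/aq. borate buffer (pH 10.5), 0 °C
Reagents that add atoms: Oxone (potassium peroxymonosulfate) [K+].[O-]S(=O)(=O)OO
Why: Shi asymmetric epoxidation by the chiral dioxirane should take the electron-rich trisubstituted alkene and leave the vinyl group, and the spiro transition state of the ent-ketone should place oxygen on the face that gives the 6S epoxide (reagent control).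

**Step 3**
Reactants: 3; 4 ethyl (triphenylphosphoranylidene)acetate
Product: 7 ethyl (2E,4S)-6-[(2S)-3,3-dimethyloxiran-2-yl]-4-methyl-4-(triethylsilyloxy)hex-2-enoate, via ozonide 5 (not isolated), via aldehyde 6 (not isolated)
Conditions: O3, CH2Cl2, −78 °C; PPh3, −78 °C → rt; then 4 (excess), rt
Reagents that add atoms: ethyl (triphenylphosphoranylidene)acetate (4) CCOC(=O)C=P(c1ccccc1)(c1ccccc1)c1ccccc1
Why: Ozonolysis cleaves the only remaining alkene and the Wittig reaction of the stabilised ylide with the neopentyl-type aldehyde should give the E-enoate; no stereocentre is touched.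

**Step 4**
Reactants: 7
Product: 8 ethyl (2E,4S,7S)-7-hydroxy-4,8-dimethyl-4-(triethylsilyloxy)nona-2,8-dienoate
Conditions: Et2Al(TMP) (prepared separately from LiTMP and Et2AlCl), toluene, 0 °C; aq. Rochelle salt
Reagents that add atoms: none
Why: Aluminium-amide isomerisation of a trisubstituted epoxide to an allylic alcohol proceeds by syn β-elimination through a cyclic transition state with proton loss from a methyl of the gem-dimethyl carbon; the C6–O bond is not broken, so C6 keeps its configuration, and the hindered non-nucleophilic amide should spare the enoate (which has no γ-hydrogen).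

**Step 5**
Reactants: 8
Product: 9 ethyl 2-[(2S,3S,6S)-3-methyl-6-(prop-1-en-2-yl)-3-(triethylsilyloxy)oxan-2-yl]acetate
Conditions: KOt-Bu (0.2 equiv), THF, 0 °C → rt
Reagents that add atoms: none
Why: Reversible intramolecular oxa-Michael addition (6-exo-trig) under alkoxide catalysis should settle on the 2,6-cis tetrahydropyran with both arms equatorial, so the new C2 centre (S) is dictated by C6.

**Step 6**
Reactants: 9
Product: 10 2-[(2S,3S,6S)-3-methyl-6-(prop-1-en-2-yl)-3-(triethylsilyloxy)oxan-2-yl]acetic acid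
Conditions: LiOH·H2O, THF/MeOH/H2O, rt; then 1 M HCl to pH 4, 0 °C
Reagents that add atoms: lithium hydroxide [Li+].[OH-]
Why: Ester saponification; the tertiary TES ether tolerates hydroxide and a brief mildly acidic work-up.

**Step 7**
Reactants: 10; 11 diazomethane
Product: 13 1-diazo-3-[(2S,3S,6S)-3-methyl-6-(prop-1-en-2-yl)-3-(triethylsilyloxy)oxan-2-yl]propan-2-one, via mixed anhydride 12 (not isolated)
Conditions: i-BuOCOCl, Et3N, Et2O, −20 °C; then CH2N2 (Et2O solution), 0 °C
Reagents that add atoms: diazomethane (11) C=[N+]=[N-]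
Why: Acylation of diazomethane by a mixed carbonic anhydride (first stage of the Arndt–Eistert sequence) gives the α-diazoketone under conditions that leave the silyl ether and the isopropenyl group alone.

**Step 8**
Reactants: 13
Product: 15 (1S,2S,5Z,8S)-2,6-dimethyl-2-(triethylsilyloxy)-11-oxabicyclo[6.2.1]undec-5-en-9-one, via oxonium ylide 14 (not isolated)
Conditions: Cu(hfacac)2 (5 mol %), CH2Cl2, reflux, slow addition of 13
Reagents that add atoms: none
Why: Copper decomposes the diazoketone to an electrophilic carbenoid at C9, the tetrahydropyran oxygen attacks it (this closes the five-membered ring O/C2/C1/C10/C9 and forms the O–C9 bond), and the resulting bicyclic allylic oxonium ylide undergoes a [2,3]-sigmatropic shift in which C9 bonds to the isopropenyl CH2 (C8) while O–C6 breaks. The closest known reaction type is the copper-catalysed tandem oxonium-ylide formation/[2,3]-rearrangement of allyl ethers tethered to diazoketones, used to make bridged medium-ring ethers. The tetrahydrofuran-3-one ring closes by 1,5 O–C bond formation at the carbenoid, and the oxonene arises by three-atom ring expansion of the tetrahydropyran through a five-centre envelope transition state. The new stereocentre C9 is fixed by the bicyclic constraint, because C8 and C3 are the two ends of the six-carbon bridge and must be cis on the tetrahydrofuran; C2 and C3 are untouched and the C6 centre is traded for the alkene. The step needs [2,3]-shift over [1,2]-shift, C–H insertion and O–H insertion, and Z over E geometry. The electron-poor Cu(hfacac)2 catalyst, the cis (diequatorial) placement of both arms on the ring oxygen and the silyl protection of the C3 oxygen should secure these.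

**Step 9**
Reactants: 15
Product: 16 (1S,2S,5Z,8S)-2-hydroxy-2,6-dimethyl-11-oxabicyclo[6.2.1]undec-5-en-9-one
Conditions: HF·pyridine, pyridine, THF, 0 °C → rt
Reagents that add atoms: none
Why: Buffered fluoride cleaves the tertiary TES ether without base, which avoids β-elimination of the β-alkoxy ketone.

**Step 10**
Reactants: 16
Product: 19 (1S,2S,5R,6R,8S)-2,5-dihydroxy-2,6-dimethyl-11-oxabicyclo[6.2.1]undecan-9-one, via silyl hydride ether 17 (not isolated), via cyclic siloxane 18 (not isolated)
Conditions: HMe2SiCl, Et3N, DMAP (cat.), CH2Cl2, 0 °C → rt, filter, concentrate; Pt2(dvds)3 (1 mol %), toluene, 60 °C; then KF, KHCO3, 30 % H2O2, THF/MeOH, rt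
Reagents that add atoms: hydrogen peroxide OO
Why: Tethered hydrosilylation followed by Tamao–Fleming oxidation: the Si–H on the C3 oxygen can only reach the alkene face on which that oxygen sits, silicon goes to the nearer, less substituted C6 (six-membered oxasilinane, exo mode) and hydrogen to C7 by syn addition, and oxidation with retention gives C6–OH and C7–H on that face, which on the Z alkene is the 6R,7R pair of the target.

**Step 11**
Reactants: 19
Product: 20 (1S,2S,5R,6R,8S)-2-hydroxy-5-methoxy-2,6-dimethyl-11-oxabicyclo[6.2.1]undecan-9-one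
Conditions: Me3OBF4, Proton-sponge, CH2Cl2, 0 °C → rt
Reagents that add atoms: trimethyloxonium tetrafluoroborate C[O+](C)C.F[B-](F)(F)F
Why: O-Methylation with a Meerwein salt under non-basic conditions should take the secondary alcohol and leave the hindered tertiary one, without enolising the ketone.

**Step 12**
Reactants: 20
Product: 21 (1S,2S,5R,6R,8S)-2-hydroxy-5-methoxy-2,6-dimethyl-11-oxabicyclo[6.2.1]undec-9-en-9-yl trifluoromethanesulfonate
Conditions: KHMDS (2.2 equiv), PhNTf2, THF, −78 °C
Reagents that add atoms: N-phenylbis(trifluoromethanesulfonimide) O=S(=O)(N(c1ccccc1)S(=O)(=O)C(F)(F)F)C(F)(F)F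
Why: Kinetic enolisation should occur at the C1 methylene (the other α-position, C9, is a bridgehead α-oxy methine) and the enolate is O-triflated; the second equivalent of base covers the tertiary alcohol, whose hindered alkoxide should not be sulfonylated at this temperature.

**Step 13**
Reactants: 21
Product: 22 1-[(1S,2S,5R,6R,8S)-2-hydroxy-5-methoxy-2,6-dimethyl-11-oxabicyclo[6.2.1]undec-9-en-9-yl]propan-1-one
Conditions: Pd(PPh3)4 (5 mol %), LiCl, CO (1 atm), Et4Sn, THF, 60 °C
Reagents that add atoms: carbon monoxide [C-]#[O+]; tetraethyltin CC[Sn](CC)(CC)CC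
Why: Carbonylative Stille coupling (oxidative addition of the enol triflate, CO insertion, ethyl transfer from tin, reductive elimination) installs C11 as a ketone and C12 with its methyl in one operation.

**Step 14**
Reactants: 22
Product: 23 (Z)-triisopropylsilyl dienol ether of 22 (C1=C10–C11(OTIPS)=C12H–CH3; methyl cis to OSi)
Conditions: TIPSOTf (1.1 equiv), Et3N, CH2Cl2, −78 → 0 °C
Reagents that add atoms: triisopropylsilyl triflate CC(C)[Si](OS(=O)(=O)C(F)(F)F)(C(C)C)C(C)C
Why: Soft enolisation of an ethyl ketone with a silyl triflate and an amine gives the (Z)-O-silyl enol ether (methyl cis to oxygen); the bulky reagent should not silylate the tertiary alcohol.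

**Step 15**
Reactants: 23; 24 methyl vinyl ketone
Product: 25 endo Diels–Alder adduct (cyclohexene with C10=C11 TIPS enol ether; C14 acetyl cis to C2; C12 methyl cis to C2; H1 anti to C14)
Conditions: 24 (5 equiv), BHT (cat.), toluene, 100 °C, sealed tube
Reagents that add atoms: methyl vinyl ketone (24) CC(=O)C=C
Why: Normal-demand Diels–Alder reaction in which the 2-silyloxy group makes C12 the nucleophilic terminus (bond to the CH2 of the enone, acetyl on C14); the dienophile adds to the dihydrofuran face opposite the oxonane bridge, which sets C1, the outside methyl of the Z enol ether becomes the C12 methyl cis to C2, and the endo rule places the acetyl cis to C2 (any exo adduct is already 26).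

**Step 16**
Reactants: 25
Product: 26 C14-epimerised adduct (acetyl trans to C2; all other centres as in 25)
Conditions: K2CO3, MeOH, rt
Reagents that add atoms: none
Why: Base-mediated epimerisation α to the methyl ketone should converge on the trans C1/C14 arrangement with the acetyl equatorial, while the silyl enol ether keeps C11/C12 from enolising.

**Step 17**
Reactants: 26
Product: 27 isopropenyl compound (C14–C(CH3)=CH2; TIPS enol ether retained)
Conditions: Ph3PCH3Br, KOt-Bu, THF, 0 °C → rt
Reagents that add atoms: methyltriphenylphosphonium bromide C[P+](c1ccccc1)(c1ccccc1)c1ccccc1.[Br-]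
Why: Wittig methylenation of the methyl ketone adds C16; C14 is already in its stable configuration and the excess ylide tolerates the tertiary alcohol.

**Step 18**
Reactants: 27
Product: 28 cis-fused C11 ketone (H10 cis to H1; C12 methyl cis to C9)
Conditions: HF·pyridine, pyridine, THF, −20 → 0 °C
Reagents that add atoms: none
Why: Protodesilylation of the silyl enol ether should protonate C10 on the face of H1 (away from the pseudo-axial C12 methyl and C14), giving the cis ring fusion that the rigid bridged tetrahydrofuran also favours thermodynamically; cold, mildly acidic conditions are chosen so that the C12 centre α to the ketone does not epimerise.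

**Step 19**
Reactants: 28
Product: 29 C11 alcohol (OH cis to the C12 methyl and to C9)
Conditions: L-Selectride, THF, −78 °C; aq. NH4Cl
Reagents that add atoms: none
Why: The bulky hydride should attack the carbonyl face opposite the two cis α-substituents (C9 on C10 and the methyl on C12), so the hydroxyl ends up cis to both, as C11 requires.

**Step 20**
Reactants: 29
Product: 30 C11 acetate (isopropenyl and tertiary C3–OH retained)
Conditions: Ac2O, pyridine, DMAP (cat.), CH2Cl2, 0 °C → rt
Reagents that add atoms: acetic anhydride CC(=O)OC(C)=O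
Why: Acylation of the secondary alcohol; the tertiary C3 hydroxyl is too hindered to react under these conditions.

**Step 21**
Reactants: 30
Product: 32 primary alcohol (C16–OH; 15R), via alkylborane 31 (not isolated)
Conditions: 9-BBN, THF, 0 °C → rt; then 30 % H2O2, aq. NaOAc, 0 °C → rt
Reagents that add atoms: hydrogen peroxide OO
Why: Anti-Markovnikov hydroboration–oxidation of the 1,1-disubstituted alkene; in the reactive conformer H14 eclipses the C=C bond and the borane should add anti to the bulkier C1 branch, which corresponds to 15R, and the buffered oxidation spares the acetate.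

**Step 22**
Reactants: 32
Product: 34 target CNP0289153.2, via primary triflate 33 (not isolated)
Conditions: Tf2O, 2,6-lutidine, CH2Cl2, −78 °C → rt
Reagents that add atoms: none
Why: The primary alcohol is triflated selectively and the tertiary C3 hydroxyl displaces the triflate intramolecularly (Williamson etherification, 7-exo-tet) to close the oxepane without touching any stereocentre.

**Compound list**
1 | (S)-(+)-linalool | CC(C)=CCC[C@](C)(O)C=C | starting material
2 | (3S)-3,7-dimethyl-3-(triethylsilyloxy)octa-1,6-diene | CC(C)=CCC[C@](C)(O[Si](CC)(CC)CC)C=C | intermediate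
3 | (3S,6S)-6,7-epoxy-3,7-dimethyl-3-(triethylsilyloxy)oct-1-ene | CC1(C)O[C@H]1CC[C@](C)(O[Si](CC)(CC)CC)C=C | intermediate
4 | ethyl (triphenylphosphoranylidene)acetate | CCOC(=O)C=P(c1ccccc1)(c1ccccc1)c1ccccc1 | starting material
5 | ozonide of 3 (1,2,4-trioxolane from the vinyl group; mixture at the trioxolane CH) | CC1(C)O[C@H]1CC[C@](C)(O[Si](CC)(CC)CC)C2OCOO2 | intermediate
6 | (2S)-4-[(2S)-3,3-dimethyloxiran-2-yl]-2-methyl-2-(triethylsilyloxy)butanal | CC1(C)O[C@H]1CC[C@](C)(O[Si](CC)(CC)CC)C=O | intermediate
7 | ethyl (2E,4S)-6-[(2S)-3,3-dimethyloxiran-2-yl]-4-methyl-4-(triethylsilyloxy)hex-2-enoate | CC1(C)O[C@H]1CC[C@](C)(O[Si](CC)(CC)CC)/C=C/C(=O)OCC | intermediate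
8 | ethyl (2E,4S,7S)-7-hydroxy-4,8-dimethyl-4-(triethylsilyloxy)nona-2,8-dienoate | C=C(C)[C@@H](O)CC[C@](C)(O[Si](CC)(CC)CC)/C=C/C(=O)OCC | intermediate
9 | ethyl 2-[(2S,3S,6S)-3-methyl-6-(prop-1-en-2-yl)-3-(triethylsilyloxy)oxan-2-yl]acetate | CCOC(=O)C[C@@H]1O[C@H](C(C)=C)CC[C@]1(C)O[Si](CC)(CC)CC | intermediate
10 | 2-[(2S,3S,6S)-3-methyl-6-(prop-1-en-2-yl)-3-(triethylsilyloxy)oxan-2-yl]acetic acid | OC(=O)C[C@@H]1O[C@H](C(C)=C)CC[C@]1(C)O[Si](CC)(CC)CC | intermediate
11 | diazomethane | C=[N+]=[N-] | starting material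
12 | isobutyl carbonic mixed anhydride of 10 | CC(C)COC(=O)OC(=O)C[C@@H]1O[C@H](C(C)=C)CC[C@]1(C)O[Si](CC)(CC)CC | intermediate
13 | 1-diazo-3-[(2S,3S,6S)-3-methyl-6-(prop-1-en-2-yl)-3-(triethylsilyloxy)oxan-2-yl]propan-2-one | [N-]=[N+]=CC(=O)C[C@@H]1O[C@H](C(C)=C)CC[C@]1(C)O[Si](CC)(CC)CC | intermediate
14 | bicyclic allylic oxonium ylide (carbanion C9 on the ring oxygen; 3-oxo-oxolanium ring fused to the tetrahydropyran) | [CH-]1C(=O)C[C@@H]2[O+]1[C@H](C(C)=C)CC[C@]2(C)O[Si](CC)(CC)CC | intermediate
15 | (1S,2S,5Z,8S)-2,6-dimethyl-2-(triethylsilyloxy)-11-oxabicyclo[6.2.1]undec-5-en-9-one | O=C1C[C@@H]2O[C@H]1C/C(C)=C\CC[C@]2(C)O[Si](CC)(CC)CC | intermediate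
16 | (1S,2S,5Z,8S)-2-hydroxy-2,6-dimethyl-11-oxabicyclo[6.2.1]undec-5-en-9-one | O=C1C[C@@H]2O[C@H]1C/C(C)=C\CC[C@]2(C)O | intermediate
17 | dimethylsilyl (Si–H) ether of 16 | O=C1C[C@@H]2O[C@H]1C/C(C)=C\CC[C@]2(C)O[SiH](C)C | intermediate
18 | tricyclic siloxane (O–SiMe2 bridge from the C3 oxygen to C6; H on C7 syn to Si) | O=C1C[C@@H]2O[C@H]1C[C@@H](C)[C@H]3CC[C@]2(C)O[Si]3(C)C | intermediate
19 | (1S,2S,5R,6R,8S)-2,5-dihydroxy-2,6-dimethyl-11-oxabicyclo[6.2.1]undecan-9-one | O=C1C[C@@H]2O[C@H]1C[C@@H](C)[C@H](O)CC[C@]2(C)O | intermediate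
20 | (1S,2S,5R,6R,8S)-2-hydroxy-5-methoxy-2,6-dimethyl-11-oxabicyclo[6.2.1]undecan-9-one | O=C1C[C@@H]2O[C@H]1C[C@@H](C)[C@H](OC)CC[C@]2(C)O | intermediate
21 | (1S,2S,5R,6R,8S)-2-hydroxy-5-methoxy-2,6-dimethyl-11-oxabicyclo[6.2.1]undec-9-en-9-yl trifluoromethanesulfonate | O=S(=O)(OC1=C[C@@H]2O[C@H]1C[C@@H](C)[C@H](OC)CC[C@]2(C)O)C(F)(F)F | intermediate
22 | 1-[(1S,2S,5R,6R,8S)-2-hydroxy-5-methoxy-2,6-dimethyl-11-oxabicyclo[6.2.1]undec-9-en-9-yl]propan-1-one | CCC(=O)C1=C[C@@H]2O[C@H]1C[C@@H](C)[C@H](OC)CC[C@]2(C)O | intermediate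
23 | (Z)-triisopropylsilyl dienol ether of 22 (methyl cis to OSi) | C/C=C(\O[Si](C(C)C)(C(C)C)C(C)C)C1=C[C@@H]2O[C@H]1C[C@@H](C)[C@H](OC)CC[C@]2(C)O | intermediate
24 | methyl vinyl ketone (but-3-en-2-one) | CC(=O)C=C | starting material
25 | endo Diels–Alder adduct (C10=C11 TIPS enol ether; C14 acetyl cis to C2; C12 methyl cis to C2) | CC(=O)[C@H]1C[C@@H](C)C(O[Si](C(C)C)(C(C)C)C(C)C)=C2[C@H]1[C@@H]3O[C@H]2C[C@@H](C)[C@H](OC)CC[C@]3(C)O | intermediate
26 | C14-epimerised adduct (C14 acetyl trans to C2) | CC(=O)[C@@H]1C[C@@H](C)C(O[Si](C(C)C)(C(C)C)C(C)C)=C2[C@H]1[C@@H]3O[C@H]2C[C@@H](C)[C@H](OC)CC[C@]3(C)O | intermediate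
27 | isopropenyl compound (C14 isopropenyl; C10=C11 TIPS enol ether) | CC(=C)[C@@H]1C[C@@H](C)C(O[Si](C(C)C)(C(C)C)C(C)C)=C2[C@H]1[C@@H]3O[C@H]2C[C@@H](C)[C@H](OC)CC[C@]3(C)O | intermediate
28 | cis-fused C11 ketone (H10 cis to H1; C12 methyl cis to C9) | CC(=C)[C@@H]1C[C@@H](C)C(=O)[C@@H]2[C@H]1[C@@H]3O[C@H]2C[C@@H](C)[C@H](OC)CC[C@]3(C)O | intermediate
29 | C11 alcohol (OH cis to C12 methyl and C9) | CC(=C)[C@@H]1C[C@@H](C)[C@@H](O)[C@@H]2[C@H]1[C@@H]3O[C@H]2C[C@@H](C)[C@H](OC)CC[C@]3(C)O | intermediate
30 | C11 acetate with C14 isopropenyl and free C3–OH | CC(=C)[C@@H]1C[C@@H](C)[C@@H](OC(C)=O)[C@@H]2[C@H]1[C@@H]3O[C@H]2C[C@@H](C)[C@H](OC)CC[C@]3(C)O | intermediate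
31 | B-alkyl-9-borabicyclo[3.3.1]nonane (boron on C16; 15S) | C(B1C2CCCC1CCC2)[C@H](C)[C@@H]1C[C@@H](C)[C@@H](OC(C)=O)[C@@H]2[C@H]1[C@@H]3O[C@H]2C[C@@H](C)[C@H](OC)CC[C@]3(C)O | intermediate
32 | primary alcohol (C16–OH; 15R; free C3–OH) | OC[C@H](C)[C@@H]1C[C@@H](C)[C@@H](OC(C)=O)[C@@H]2[C@H]1[C@@H]3O[C@H]2C[C@@H](C)[C@H](OC)CC[C@]3(C)O | intermediate
33 | primary triflate of 32 (C16–OTf) | O=S(=O)(OC[C@H](C)[C@@H]1C[C@@H](C)[C@@H](OC(C)=O)[C@@H]2[C@H]1[C@@H]3O[C@H]2C[C@@H](C)[C@H](OC)CC[C@]3(C)O)C(F)(F)F | intermediate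
34 | CNP0289153.2 | CO[C@@H]1CC[C@]2(C)OC[C@H](C)[C@@H]3C[C@@H](C)[C@@H](OC(C)=O)[C@@H]4[C@H]3[C@@H]2O[C@H]4C[C@H]1C | target

**Totals and risks**
Total step count: 22. Longest linear sequence: 22 steps (from 1).

Most likely to fail:

Step 10. The platinum-catalysed Si–H addition may not reach the C6=C7 bond across the nine-membered ring, may place silicon on C7, or may be outrun by alkene isomerisation, so the C6/C7 pair would not be set. The fallback sets out from 16 and returns at 19. Vanadium-catalysed hydroxyl-directed epoxidation (VO(acac)2, t-BuOOH) should deliver oxygen to the alkene face syn to the C3 hydroxyl and give the epoxy alcohol (5,6-epoxide syn to the C2 hydroxyl, bicyclo numbering) F1, which that syn hydroxyl cannot open. Titanocene(III) chloride (Cp2TiCl2, Mn, THF) opens it homolytically at the tertiary carbon and, after β-hydrogen loss, gives the allylic alcohol with an exocyclic methylene on C7, F2, with the C6–O bond retained. Hydroxyl-directed hydrogenation with [Ir(cod)(PCy3)(py)]PF6 and H2 then adds hydrogen to C7 syn to both hydroxyls and gives 19.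

Step 21. Facial discrimination in the hydroboration of the isopropenyl group may be poor, which would give a mixture at C15 that the closed ring cannot correct. The fallback sets out from 30 and returns at 32. Allylic hydroxylation of the isopropenyl methyl (SeO2 cat., t-BuOOH) gives the 2-substituted allylic alcohol (C14–C(=CH2)–CH2OH) F3. Its hydrogenation with a chiral iridium phosphine–oxazoline (or Ru–BINAP) catalyst places the C15 hydrogen under ligand control, with the ligand enantiomer chosen for the 15R product, and gives 32.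

Step 8. The copper carbenoid may divert into a [1,2]-shift, C–H insertion or dimerisation, or the ylide may rearrange through the conformer that leads to the E-oxonene. The fallback sets out from 9 and returns at 15 and generates the same α-oxo carbene oxidatively from an alkyne. DIBAL-H (CH2Cl2, −78 °C) reduces the ester to the aldehyde 2-[(2S,3S,6S)-3-methyl-6-(prop-1-en-2-yl)-3-(triethylsilyloxy)oxan-2-yl]acetaldehyde F4. The Ohira–Bestmann reagent (K2CO3, MeOH) converts it to the terminal alkyne (2S,3S,6S)-3-methyl-6-(prop-1-en-2-yl)-2-(prop-2-yn-1-yl)-3-(triethylsilyloxy)oxane F5. Gold(I)-catalysed oxidation with 8-methylquinoline N-oxide ((IPr)AuNTf2, 1,2-dichloroethane) puts oxygen on the internal alkyne carbon and a gold carbene on the terminal one; the ring oxygen captures it with the same O–C9 closure and the [2,3]-shift gives 15.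

**Further compounds**
F1 | step 10 | (5,6)-epoxide of 16 with the epoxide oxygen syn to the C2 hydroxyl (bicyclo numbering) | O=C1C[C@@H]2O[C@H]1C[C@]3(C)O[C@@H]3CC[C@]2(C)O
F2 | step 10 | (1S,2S,5R,8S)-2,5-dihydroxy-2-methyl-6-methylidene-11-oxabicyclo[6.2.1]undecan-9-one | O=C1C[C@@H]2O[C@H]1CC(=C)[C@H](O)CC[C@]2(C)O
F3 | step 21 | allylic alcohol from 30 (C14–C(=CH2)–CH2OH) | OCC(=C)[C@@H]1C[C@@H](C)[C@@H](OC(C)=O)[C@@H]2[C@H]1[C@@H]3O[C@H]2C[C@@H](C)[C@H](OC)CC[C@]3(C)O
F4 | step 8 | 2-[(2S,3S,6S)-3-methyl-6-(prop-1-en-2-yl)-3-(triethylsilyloxy)oxan-2-yl]acetaldehyde | O=CC[C@@H]1O[C@H](C(C)=C)CC[C@]1(C)O[Si](CC)(CC)CC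
F5 | step 8 | (2S,3S,6S)-3-methyl-6-(prop-1-en-2-yl)-2-(prop-2-yn-1-yl)-3-(triethylsilyloxy)oxane | C#CC[C@@H]1O[C@H](C(C)=C)CC[C@]1(C)O[Si](CC)(CC)CC
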